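**Assumption:** plakortolide numbering is used for the core (C1 lactone carbonyl, C2 CH2, C3 peroxy methine, C4 lactone-bearing quaternary carbon, C5 CH2, C6 peroxy quaternary carbon). In this numbering the target is (3R,4R,6S), with a cis ring fusion and the C4 and C6 methyl groups cis.

## Retrosynthetic overview

1. Target ⇐ aryl TBS ether 20 ⇐ intramolecular oxa-Michael addition of the C6 hydroperoxide 19 onto a butenolide; this closes the 1,2-dioxane (second ring) and the cis fusion fixes C3.
2. Hydroperoxide ⇐ cobalt-catalysed hydroperoxysilylation of the 1,1-disubstituted alkene of butenolide 17. C6 forms without control, and the epimers are separated after ring closure.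
3. Butenolide 17 (first ring) ⇐ α-hydroxy aldehyde 15 + Ph3P=C=C=O; 15 ⇐ aldol adduct 12 by methylenation, reduction and oxidation.
4. Key C4–C5 bond: enantioselective Mukaiyama aldol of enol silane 9 (from methyl ketone 8) with methyl pyruvate 10, which sets C4.
5. Ketone 8 ⇐ methyl undec-10-enoate 1 + 4-bromophenyl benzyl ether 2 by B-alkyl Suzuki coupling.

## Route

Step 1
Reactants: 1 methyl undec-10-enoate; 2 1-(benzyloxy)-4-bromobenzene
Product: 4 methyl 11-[4-(benzyloxy)phenyl]undecanoate, via alkylborane 3 (not isolated)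
Conditions: 9-BBN, THF, 0 °C to rt; then 2, PdCl2(dppf) (3 mol %), K2CO3, DMF/H2O, 50 °C
Reagents that add atoms: none
Why: Anti-Markovnikov hydroboration followed by B-alkyl Suzuki–Miyaura coupling forms the aryl–C(sp3) bond and tolerates the methyl ester under carbonate base; no stereocenter is formed.

Step 2
Reactants: 4 methyl 11-[4-(benzyloxy)phenyl]undecanoate
Product: 5 methyl 11-(4-hydroxyphenyl)undecanoate
Conditions: H2 (1 atm), 10% Pd/C, EtOAc/MeOH, rt
Reagents that add atoms: none
Why: Catalytic hydrogenolysis cleaves the benzyl aryl ether cleanly, so the phenol can carry a silyl group that is removable at the end without any reducing conditions.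

Step 3
Reactants: 5 methyl 11-(4-hydroxyphenyl)undecanoate
Product: 6 methyl 11-{4-[(tert-butyldimethylsilyl)oxy]phenyl}undecanoate
Conditions: TBSCl, imidazole, DMF, rt
Reagents that add atoms: tert-butyldimethylsilyl chloride, CC(C)(C)[Si](C)(C)Cl
Why: Imidazole-promoted silylation gives the aryl TBS ether, which is stable to the organometallic, Lewis-acid and radical steps ahead.

Step 4
Reactants: 6 methyl 11-{4-[(tert-butyldimethylsilyl)oxy]phenyl}undecanoate
Product: 7 11-{4-[(tert-butyldimethylsilyl)oxy]phenyl}-N-methoxy-N-methylundecanamide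
Conditions: MeNHOMe·HCl, i-PrMgCl, THF, −20 to 0 °C; then 1 M HCl
Reagents that add atoms: N,O-dimethylhydroxylamine hydrochloride, CNOC.Cl
Why: The magnesium amide formed in the flask converts the ester directly into the Weinreb amide (aminolysis).

Step 5
Reactants: 7 11-{4-[(tert-butyldimethylsilyl)oxy]phenyl}-N-methoxy-N-methylundecanamide
Product: 8 12-{4-[(tert-butyldimethylsilyl)oxy]phenyl}dodecan-2-one
Conditions: MeMgBr, THF, 0 °C; then 1 M HCl, 0 °C
Reagents that add atoms: methylmagnesium bromide, C[Mg]Br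
Why: Grignard addition to a Weinreb amide stops at the chelated tetrahedral adduct, so only the methyl ketone is released on quench.

Step 6
Reactants: 8 12-{4-[(tert-butyldimethylsilyl)oxy]phenyl}dodecan-2-one
Product: 9 tert-butyldimethyl(4-{11-[(trimethylsilyl)oxy]dodec-11-en-1-yl}phenoxy)silane
Conditions: TMSCl, LiN(i-Pr)2 (commercial solution), THF, −78 °C (in situ trapping); pentane, filtration, used crude
Reagents that add atoms: chlorotrimethylsilane, C[Si](C)(C)Cl
Why: Kinetic deprotonation at the unhindered methyl group with immediate silyl trapping gives the terminal enol silane (kinetic enolate formation, expected ≥9:1 over the internal isomers).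

Step 7
Reactants: 9 tert-butyldimethyl(4-{11-[(trimethylsilyl)oxy]dodec-11-en-1-yl}phenoxy)silane; 10 methyl pyruvate
Product: 12 methyl (2R)-14-{4-[(tert-butyldimethylsilyl)oxy]phenyl}-2-hydroxy-2-methyl-4-oxotetradecanoate, via trimethylsilyl ether 11 (not isolated)
Conditions: [Cu((R,R)-t-Bu-box)](OTf)2 (10 mol %, from Cu(OTf)2 and 2,2′-(propane-2,2-diyl)bis[(4R)-4-tert-butyl-4,5-dihydrooxazole]), THF, −78 °C; then 1 M HCl, THF, rt
Reagents that add atoms: none
Why: In this enantioselective Mukaiyama aldol the pyruvate chelates the square-planar copper bis(oxazoline) Lewis acid through both carbonyls, the tert-butyl groups of the (R,R)-ligand block the si face, and the enol silane adds to the re face of the ketone to set C4 as R (about 93–96% ee expected, checked by chiral HPLC); mild acid then removes the transferred TMS group.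

Step 8
Reactants: 12 methyl (2R)-14-{4-[(tert-butyldimethylsilyl)oxy]phenyl}-2-hydroxy-2-methyl-4-oxotetradecanoate
Product: 13 methyl (2R)-14-{4-[(tert-butyldimethylsilyl)oxy]phenyl}-2-hydroxy-2-methyl-4-methylidenetetradecanoate
Conditions: Zn, CH2Br2, TiCl4, THF (pre-formed reagent); CH2Cl2, 0 °C to rt
Reagents that add atoms: dibromomethane, BrCBr
Why: Takai–Lombardo methylenation with the non-basic zinc/titanium gem-dimetallic reagent converts the ketone, not the ester, into the 1,1-disubstituted alkene and avoids the retro-aldol or β-elimination that a basic Wittig ylide would cause in this β-hydroxy ketone; C4 is untouched.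

Step 9
Reactants: 13 methyl (2R)-14-{4-[(tert-butyldimethylsilyl)oxy]phenyl}-2-hydroxy-2-methyl-4-methylidenetetradecanoate
Product: 14 (2R)-14-{4-[(tert-butyldimethylsilyl)oxy]phenyl}-2-methyl-4-methylidenetetradecane-1,2-diol
Conditions: LiBH4, MeOH (1 equiv), THF, 0 °C to rt
Reagents that add atoms: none
Why: Borohydride reduction of the chelation-activated α-hydroxy ester gives the 1,2-diol without touching the alkene or the aryl silyl ether.

Step 10
Reactants: 14 (2R)-14-{4-[(tert-butyldimethylsilyl)oxy]phenyl}-2-methyl-4-methylidenetetradecane-1,2-diol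
Product: 15 (2R)-14-{4-[(tert-butyldimethylsilyl)oxy]phenyl}-2-hydroxy-2-methyl-4-methylidenetetradecanal
Conditions: IBX, DMSO/THF, rt; used crude
Reagents that add atoms: none
Why: IBX oxidation takes the primary alcohol to the aldehyde, cannot oxidise the tertiary alcohol and does not cleave the 1,2-diol.

Step 11
Reactants: 15 (2R)-14-{4-[(tert-butyldimethylsilyl)oxy]phenyl}-2-hydroxy-2-methyl-4-methylidenetetradecanal
Product: 17 (5R)-5-(12-{4-[(tert-butyldimethylsilyl)oxy]phenyl}-2-methylidenedodecyl)-5-methylfuran-2(5H)-one, via phosphorane ester 16 (not isolated)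
Conditions: Ph3P=C=C=O, toluene, 90 °C (0.02 M)
Reagents that add atoms: (triphenylphosphoranylidene)ketene, O=C=C=P(c1ccccc1)(c1ccccc1)c1ccccc1
Why: The tertiary alcohol adds across the ketene C=C of the Bestmann ylide and the resulting stabilised ylide ester closes by intramolecular Wittig olefination on the neighbouring aldehyde, so the butenolide alkene is necessarily cis and C4 is not involved.

Step 12
Reactants: 17 (5R)-5-(12-{4-[(tert-butyldimethylsilyl)oxy]phenyl}-2-methylidenedodecyl)-5-methylfuran-2(5H)-one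
Product: 18 (5R)-5-{12-{4-[(tert-butyldimethylsilyl)oxy]phenyl}-2-methyl-2-[(triethylsilyl)peroxy]dodecyl}-5-methylfuran-2(5H)-one (about 1:1 mixture of C2′ epimers)
Conditions: Co(thd)2 (10 mol %; thd = 2,2,6,6-tetramethylheptane-3,5-dionate), O2 (1 atm), Et3SiH, ClCH2CH2Cl, rt
Reagents that add atoms: dioxygen, O=O; triethylsilane, CC[SiH](CC)CC
Why: In this Mukaiyama–Isayama hydroperoxysilylation, hydrogen-atom transfer to the electron-rich 1,1-disubstituted alkene gives the tertiary C6 radical, which traps O2 and is silylated (Markovnikov) faster than the hindered, electron-poor butenolide alkene reacts; the planar radical is remote from C4, so both C6 configurations form and are carried on together.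

Step 13
Reactants: 18 (5R)-5-{12-{4-[(tert-butyldimethylsilyl)oxy]phenyl}-2-methyl-2-[(triethylsilyl)peroxy]dodecyl}-5-methylfuran-2(5H)-one (epimer mixture)
Product: 20 (1R,4S,6R)-4-(10-{4-[(tert-butyldimethylsilyl)oxy]phenyl}decyl)-4,6-dimethyl-2,3,7-trioxabicyclo[4.3.0]nonan-8-one (plakortolide S TBS ether; 3R,4R,6S in plakortolide numbering), via hydroperoxide 19 (not isolated)
Conditions: HCl (cat.), MeOH, 0 °C; evaporate; then Et2NH (0.5 equiv), CF3CH2OH, rt; SiO2 chromatography/HPLC to remove the C6 epimer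
Reagents that add atoms: none
Why: Acidic methanolysis frees the hydroperoxide, which undergoes amine-promoted 6-exo intramolecular oxa-Michael addition to the butenolide; the tether can reach C3 only from the face carrying the side chain, so the fusion is cis and C3 is fixed as R by C4, and the (6S) diastereomer (about half of the material) is separated from its (6R) epimer and assigned by NOESY.

Step 14
Reactants: 20 plakortolide S TBS ether
Product: 21 plakortolide S, (1R,4S,6R)-4-[10-(4-hydroxyphenyl)decyl]-4,6-dimethyl-2,3,7-trioxabicyclo[4.3.0]nonan-8-one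
Conditions: KHF2, MeOH, rt
Reagents that add atoms: none
Why: Bifluoride desilylation cleaves the aryl silyl ether under near-neutral conditions that leave the peroxide, the lactone and all three stereocenters intact.

## Compound list

1 | methyl undec-10-enoate | C=CCCCCCCCCC(=O)OC | starting material
2 | 1-(benzyloxy)-4-bromobenzene | Brc1ccc(OCc2ccccc2)cc1 | starting material
3 | methyl 11-(9-borabicyclo[3.3.1]nonan-9-yl)undecanoate | COC(=O)CCCCCCCCCCB1C2CCCC1CCC2 | intermediate (not isolated)
4 | methyl 11-[4-(benzyloxy)phenyl]undecanoate | COC(=O)CCCCCCCCCCc1ccc(OCc2ccccc2)cc1 | intermediate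
5 | methyl 11-(4-hydroxyphenyl)undecanoate | COC(=O)CCCCCCCCCCc1ccc(O)cc1 | intermediate
6 | methyl 11-{4-[(tert-butyldimethylsilyl)oxy]phenyl}undecanoate | COC(=O)CCCCCCCCCCc1ccc(O[Si](C)(C)C(C)(C)C)cc1 | intermediate
7 | 11-{4-[(tert-butyldimethylsilyl)oxy]phenyl}-N-methoxy-N-methylundecanamide | CON(C)C(=O)CCCCCCCCCCc1ccc(O[Si](C)(C)C(C)(C)C)cc1 | intermediate
8 | 12-{4-[(tert-butyldimethylsilyl)oxy]phenyl}dodecan-2-one | CC(=O)CCCCCCCCCCc1ccc(O[Si](C)(C)C(C)(C)C)cc1 | intermediate
9 | tert-butyldimethyl(4-{11-[(trimethylsilyl)oxy]dodec-11-en-1-yl}phenoxy)silane (terminal enol silane) | C=C(O[Si](C)(C)C)CCCCCCCCCCc1ccc(O[Si](C)(C)C(C)(C)C)cc1 | intermediate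
10 | methyl pyruvate (methyl 2-oxopropanoate) | CC(=O)C(=O)OC | starting material
11 | methyl (2R)-14-{4-[(tert-butyldimethylsilyl)oxy]phenyl}-2-methyl-4-oxo-2-[(trimethylsilyl)oxy]tetradecanoate | COC(=O)[C@](C)(O[Si](C)(C)C)CC(=O)CCCCCCCCCCc1ccc(O[Si](C)(C)C(C)(C)C)cc1 | intermediate (not isolated)
12 | methyl (2R)-14-{4-[(tert-butyldimethylsilyl)oxy]phenyl}-2-hydroxy-2-methyl-4-oxotetradecanoate | COC(=O)[C@](C)(O)CC(=O)CCCCCCCCCCc1ccc(O[Si](C)(C)C(C)(C)C)cc1 | intermediate
13 | methyl (2R)-14-{4-[(tert-butyldimethylsilyl)oxy]phenyl}-2-hydroxy-2-methyl-4-methylidenetetradecanoate | COC(=O)[C@](C)(O)CC(=C)CCCCCCCCCCc1ccc(O[Si](C)(C)C(C)(C)C)cc1 | intermediate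
14 | (2R)-14-{4-[(tert-butyldimethylsilyl)oxy]phenyl}-2-methyl-4-methylidenetetradecane-1,2-diol | OC[C@](C)(O)CC(=C)CCCCCCCCCCc1ccc(O[Si](C)(C)C(C)(C)C)cc1 | intermediate
15 | (2R)-14-{4-[(tert-butyldimethylsilyl)oxy]phenyl}-2-hydroxy-2-methyl-4-methylidenetetradecanal | O=C[C@](C)(O)CC(=C)CCCCCCCCCCc1ccc(O[Si](C)(C)C(C)(C)C)cc1 | intermediate
16 | (2R)-14-{4-[(tert-butyldimethylsilyl)oxy]phenyl}-2-methyl-4-methylidene-1-oxotetradecan-2-yl (triphenyl-λ5-phosphanylidene)acetate | O=C[C@](C)(OC(=O)C=P(c1ccccc1)(c1ccccc1)c1ccccc1)CC(=C)CCCCCCCCCCc1ccc(O[Si](C)(C)C(C)(C)C)cc1 | intermediate (not isolated)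
17 | (5R)-5-(12-{4-[(tert-butyldimethylsilyl)oxy]phenyl}-2-methylidenedodecyl)-5-methylfuran-2(5H)-one | C=C(CCCCCCCCCCc1ccc(O[Si](C)(C)C(C)(C)C)cc1)C[C@@]1(C)OC(=O)C=C1 | intermediate
18 | (5R)-5-{12-{4-[(tert-butyldimethylsilyl)oxy]phenyl}-2-methyl-2-[(triethylsilyl)peroxy]dodecyl}-5-methylfuran-2(5H)-one, about 1:1 mixture of epimers at the peroxy carbon (left undefined in the SMILES) | CC(CCCCCCCCCCc1ccc(O[Si](C)(C)C(C)(C)C)cc1)(OO[Si](CC)(CC)CC)C[C@@]1(C)OC(=O)C=C1 | intermediate
19 | (5R)-5-(12-{4-[(tert-butyldimethylsilyl)oxy]phenyl}-2-hydroperoxy-2-methyldodecyl)-5-methylfuran-2(5H)-one, same epimer mixture | CC(CCCCCCCCCCc1ccc(O[Si](C)(C)C(C)(C)C)cc1)(OO)C[C@@]1(C)OC(=O)C=C1 | intermediate (not isolated)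
20 | (1R,4S,6R)-4-(10-{4-[(tert-butyldimethylsilyl)oxy]phenyl}decyl)-4,6-dimethyl-2,3,7-trioxabicyclo[4.3.0]nonan-8-one (cis-fused; 3R,4R,6S in plakortolide numbering) | C[C@]1(CCCCCCCCCCc2ccc(O[Si](C)(C)C(C)(C)C)cc2)C[C@@]2(C)OC(=O)C[C@H]2OO1 | intermediate
21 | plakortolide S, (1R,4S,6R)-4-[10-(4-hydroxyphenyl)decyl]-4,6-dimethyl-2,3,7-trioxabicyclo[4.3.0]nonan-8-one | C[C@]1(CCCCCCCCCCc2ccc(O)cc2)C[C@@]2(C)OC(=O)C[C@H]2OO1 | target

## Step count and risks

Total steps: 14. Longest linear sequence: 14 steps (1 → 21); compounds 2 and 10 are purchased.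

The enantiopurity of the final product equals that of the aldol in step 7 (expected about 93–96% ee), because the minor enantiomer is not removed by the later achiral separations. Step 13 discards roughly half the material as the C6 epimer.

The three steps most likely to fail:

**Step 7 (enantioselective aldol).** The ee with this long-chain enol silane, or its regiochemical purity, may fall short. The fallback takes the C4 center from (S)-lactic acid by self-regeneration of stereocenters; it sets out from ester 6 and comes back at diol 14. (S)-Lactic acid and pivalaldehyde (TsOH, pentane, water removal) give the cis acetal (2S,5S)-2-tert-butyl-5-methyl-1,3-dioxolan-4-one F1. Ester 6 with Me3SiCH2MgCl/CeCl3 (THF, −78 °C to rt) gives the bis(silylmethyl) carbinol F2, which on silica gel undergoes Peterson elimination to the allylsilane F3. NBS (CH2Cl2, propylene oxide, −78 °C) converts F3 into the allylic bromide F4. The lithium enolate of F1 (LiN(i-Pr)2, THF, −78 °C) is alkylated by F4 on the face opposite the tert-butyl group to give the alkylated dioxolanone F5 (expected dr > 95:5; the new group replaces the lactate hydrogen with retention, which corresponds to R at C4). LiBH4 (THF, 0 °C to rt) reduces F5 to diol 14, and the route continues with step 10.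

**Step 11 (butenolide from the tertiary α-hydroxy aldehyde).** Addition of the hindered tertiary alcohol to the ylide may be slow, or the aldehyde may oligomerise. The fallback builds the ring by metathesis; it sets out from aldehyde 15 and comes back at butenolide 17. Wittig methylenation (Ph3P=CH2, 2.5 equiv, THF, −78 to 0 °C) gives the tertiary allylic alcohol F6. Acryloyl chloride with i-Pr2NEt and DMAP (CH2Cl2, 0 °C to rt) gives the acrylate F7. Ring-closing metathesis with second-generation Grubbs catalyst (CH2Cl2, 40 °C) closes the five-membered ring between the vinyl and acrylate groups, which is faster than any reaction of the 1,1-disubstituted alkene, and delivers 17.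

**Step 12 (chemoselective hydroperoxysilylation).** The butenolide alkene may compete for the cobalt hydride. The fallback installs the peroxide before any conjugated alkene exists; it sets out from diol 14 and comes back at silyl peroxide 18. Diol 14 under the same Co(thd)2/O2/Et3SiH conditions gives the silylperoxy diol F8 (both C4 epimers), and IBX (DMSO, rt) gives the silylperoxy hydroxy aldehyde F9. Still–Gennari olefination ((CF3CH2O)2P(O)CH2CO2Me, KN(SiMe3)2, 18-crown-6, THF, −78 °C) gives the Z-enoate F10, which lactonises on standing or with PPTS (CH2Cl2, rt) to 18. The route then continues with step 13. This fallback does not improve the C6 ratio, which remains about 1:1.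

## Further compounds

F1 | step 7 | (2S,5S)-2-tert-butyl-5-methyl-1,3-dioxolan-4-one | C[C@@H]1O[C@H](C(C)(C)C)OC1=O
F2 | step 7 | 2-(10-{4-[(tert-butyldimethylsilyl)oxy]phenyl}decyl)-1,3-bis(trimethylsilyl)propan-2-ol | C[Si](C)(C)CC(O)(C[Si](C)(C)C)CCCCCCCCCCc1ccc(O[Si](C)(C)C(C)(C)C)cc1
F3 | step 7 | tert-butyldimethyl(4-{11-[(trimethylsilyl)methyl]dodec-11-en-1-yl}phenoxy)silane | C=C(C[Si](C)(C)C)CCCCCCCCCCc1ccc(O[Si](C)(C)C(C)(C)C)cc1
F4 | step 7 | {4-[11-(bromomethyl)dodec-11-en-1-yl]phenoxy}(tert-butyl)dimethylsilane | C=C(CBr)CCCCCCCCCCc1ccc(O[Si](C)(C)C(C)(C)C)cc1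
F5 | step 7 | (2S,5R)-2-tert-butyl-5-(12-{4-[(tert-butyldimethylsilyl)oxy]phenyl}-2-methylidenedodecyl)-5-methyl-1,3-dioxolan-4-one | C[C@]1(CC(=C)CCCCCCCCCCc2ccc(O[Si](C)(C)C(C)(C)C)cc2)O[C@H](C(C)(C)C)OC1=O
F6 | step 11 | (3R)-15-{4-[(tert-butyldimethylsilyl)oxy]phenyl}-3-methyl-5-methylidenepentadec-1-en-3-ol | C=C[C@](C)(O)CC(=C)CCCCCCCCCCc1ccc(O[Si](C)(C)C(C)(C)C)cc1
F7 | step 11 | (3R)-15-{4-[(tert-butyldimethylsilyl)oxy]phenyl}-3-methyl-5-methylidenepentadec-1-en-3-yl prop-2-enoate | C=CC(=O)O[C@@](C)(C=C)CC(=C)CCCCCCCCCCc1ccc(O[Si](C)(C)C(C)(C)C)cc1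
F8 | step 12 | (2R)-14-{4-[(tert-butyldimethylsilyl)oxy]phenyl}-2,4-dimethyl-4-[(triethylsilyl)peroxy]tetradecane-1,2-diol (both C4 epimers) | OC[C@](C)(O)CC(C)(OO[Si](CC)(CC)CC)CCCCCCCCCCc1ccc(O[Si](C)(C)C(C)(C)C)cc1
F9 | step 12 | (2R)-14-{4-[(tert-butyldimethylsilyl)oxy]phenyl}-2-hydroxy-2,4-dimethyl-4-[(triethylsilyl)peroxy]tetradecanal (both C4 epimers) | O=C[C@](C)(O)CC(C)(OO[Si](CC)(CC)CC)CCCCCCCCCCc1ccc(O[Si](C)(C)C(C)(C)C)cc1
F10 | step 12 | methyl (2Z,4R)-16-{4-[(tert-butyldimethylsilyl)oxy]phenyl}-4-hydroxy-4,6-dimethyl-6-[(triethylsilyl)peroxy]hexadec-2-enoate (both C6 epimers) | COC(=O)/C=C\[C@](C)(O)CC(C)(OO[Si](CC)(CC)CC)CCCCCCCCCCc1ccc(O[Si](C)(C)C(C)(C)C)cc1
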